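The numbers in the tables come from a simulation for substances that don't exist.

Time lets me reduce this flask to one number: the question stands at 25 h, and I ask whether the flask has forgotten its path by then.

| setting | ochre | green | flask |
|---|---|---|---|
| solid substrate | 0.050 M | 0.050 M | 0.050 M |
| reagent | 1.2 equiv | 1.2 equiv | 1.20 equiv |
| second substrate | 1 equiv (in portions, 4) | 0.50 equiv (in portions, 4) | 1.00 equiv (in portions, 4) |
| remark | the very flask that is asked about, followed so far; portions every 12 min | run made earlier; portions every 12 min | the portions of second substrate follow each other after 12 min, the first at the start |
| time |  |  | 25 h |

- ochre (time / h: solid substrate / %, target / %): 0.500: 68.3, 2.2; 1.33: 33.8, 7.2; 2.50: 0, 9.2; 4.00: 1.1, 4.9; 6.00: 0, 4.8; 8.00: 0, 3.5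
- green (time / h: solid substrate / %, target / %): 1.33: 33.3, 7.0; 2.50: 0, 8.7; 4.00: 0, 4.9; 6.00: 2.4, 3.7; 10.0: 0.6, 1.3; 20.0: 0, 2.4

(scatter of a reading: 1 percentage point)

* at 25 h, what has stopped the reaction, if anything has (for what has run out or reacted, a solid counts together with what of it has only dissolved) (forward and back rates have come level / the reagent has run out first / all of the solid substrate has reacted / it is still moving)
* part of the solid substrate that has turned into other species by 25 h (what has only dissolved does not count)
* the target standing at 25 h, as a percentage of the solid substrate charged
* the starting material standing at 25 h, as a percentage of the solid substrate charged
* amount of target if the flask were left three thousand times as long, in percent of the solid substrate charged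

- as a solid, counted per litre of solution: solid substrate
- at the start none of the solid substrate is in solution
- what has only dissolved of solid substrate counts as not reacted
- what has gone from starting material into another species counts as reacted, even if it can come back
- the reaction counts as stopped when no species that holds the solid substrate changes by six tenths of a point or more over the second half of the time
- starting material means what is dissolved; the solid is not counted in it

In the green flask the target falls from 8.7% at 2.50 h to 1.3% at 10.0 h and 2.4% at 20.0 h. Those last two readings average 1.85%. I define ρ, the target odds, as target divided by the rest of the material from the solid substrate; as a reading of the green flask, with its scatter, ρ = 0.0188. Even odds, 1, are the zero of my scale, and the green flask reads far below them. If target forms reversibly with one reagent and the rest keeps its make-up, ρ scales with free reagent.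

Is one number enough? In the green flask the target's excess over the tail, between 2.50 h and 6.00 h, reads as a time constant of 2.67 h, much shorter than 25 h, so I estimate that the path is forgotten by then. With 0.50 equiv of second substrate in the green flask and 1 equiv in the ochre flask, the target reads 4.9% against 4.9% at 4.00 h, so I carry ρ to the asked flask, with its equal reagent charge, and expect target 1.85%. But ρ does not say how the rest divides, and no reading shows starting material.

The forecast reads the tail as “a low plateau, meaning a reversible balance” and gives: forward and back rates have come level; conversion 97%; target 1.8%; starting material 1.5%; long-term target 1.7%. The flask gives: forward and back rates have come level; conversion 93.3%; target 1.92%; starting material 6.72%; long-term target 1.92%.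

    starting material ⇌ dormant form (K = 13.6, k = 0.0167 min⁻¹)
    starting material + reagent ⇌ target (K = 5.66 M⁻¹, k = 0.161 M⁻¹ min⁻¹)
    second substrate + reagent ⇌ second product (K = 4.00 M⁻¹, k = 0.0538 M⁻¹ min⁻¹)
    solid substrate ⇌ starting material, rate k4*(cs4 - [starting material]) while solid is left; crystals form when [starting material] > cs4 (solubility = 27.0 mM, k = 0.0259 min⁻¹)

The forward half-life of starting material going to dormant form, 0.69 h, is short against 25 h. At 25.0 h that forward rate is 2.0 times the forward rate of starting material with reagent to target. The dormant form, the resting state, then holds 91.4% of the solid substrate charged, and the flask's odds are 0.0196. Taking my ρ, read in the green flask, as the asked flask's and scaling it by free reagent to a neighbour flask with 4.80 equiv of reagent, its other charges unchanged, gives odds of 0.0794, or target 7.35%; that neighbour stands at 7.63%.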